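**Strategy.** Both end groups are the same (2R,3R)-2,3-dihydroxy-β ring, so one silyl-differentiated C15 phosphonium salt serves both ends of a C15 + C10 + C15 assembly; the portion destined for ring B loses its O3 triethylsilyl group before coupling, leaving one hydroxyl for sulfation. Each ring is disconnected at C1–C6: the C2 carbinol beside the gem-dimethyl carbon C1, together with the C5=C6 olefin, is the imprint of a 1,2-epoxide opened at its tertiary carbon and captured by a trisubstituted alkene. A titanocene-mediated radical epoxide–olefin cyclization of an acyclic epoxygeranyl acetate closes the six-membered ring, creates quaternary C1 and releases O2 with the epoxide's configuration; the precursor is a linear C10 chain from two C5 units.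

Key step: step 7

Remarks. Carotenoid numbering is used for the end group: C1 gem-dimethyl carbon, C2 and C3 carbinol carbons, C4 methylene, C5 methyl-bearing and C6 chain-bearing olefinic carbons, C7 first chain carbon, C18 the methyl on C5. Ring A is the unsulfated ring, ring B the sulfated one. Assumption: the sulfate monoester is written as the free hydrogen sulfate, as in the target; it would be handled as its pyridinium or sodium salt and protonated on a cold acidic resin just before isolation.

**Step 1**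
Reactants: 1 methyl 3-methylbut-2-enoate
Product: 2 tert-butyl[(1-methoxy-3-methylbuta-1,3-dien-1-yl)oxy]dimethylsilane
Conditions: LiN(iPr)2, THF/DMPU, −78 °C; TBSCl, −78 °C → rt
Reagents that add atoms: tert-butyldimethylsilyl chloride, CC(C)(C)[Si](C)(C)Cl
Why: LiN(iPr)2 removes a γ-proton of the senecioate and the lithium dienolate is O-silylated (silyl ketene acetal formation), giving the silyl dienol ether without creating a stereocentre.

**Step 2**
Reactants: 2 tert-butyl[(1-methoxy-3-methylbuta-1,3-dien-1-yl)oxy]dimethylsilane; 3 3-methylbut-2-enal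
Product: 4 methyl (2E,5R)-5-hydroxy-3,7-dimethylocta-2,6-dienoate
Conditions: SiCl4 (1.1 equiv), chiral bisphosphoramide (2 mol%; two (R)-N,N'-dimethyl-1,1'-binaphthyl-2,2'-diamine phosphoramide units joined through N,N'-dimethylpentane-1,5-diamine, the antipode that directs Re-face attack), iPr2NEt (10 mol%), CH2Cl2, −78 °C; aq. NaHCO3
Reagents that add atoms: none
Why: In this catalytic enantioselective vinylogous Mukaiyama aldol reaction the phosphoramide-bound trichlorosilyl cation activates the enal and the dienolate attacks through its γ-carbon in an open transition state, so that Re-face attack sets the 5R carbinol (the future C3) and the s-trans diene gives the 2E enoate.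

**Step 3**
Reactants: 4 methyl (2E,5R)-5-hydroxy-3,7-dimethylocta-2,6-dienoate
Product: 5 methyl (2E,5R)-5-[(2S)-3,3-dimethyloxiran-2-yl]-5-hydroxy-3-methylpent-2-enoate
Conditions: mCPBA (1.1 equiv), NaHCO3, CH2Cl2, 0 °C
Reagents that add atoms: 3-chloroperoxybenzoic acid, OOC(=O)c1cccc(Cl)c1
Why: Prilezhaev epoxidation is chemoselective for the electron-rich trisubstituted olefin over the enoate, and hydroxyl-directed delivery in the conformer that avoids allylic 1,3-strain with the cis-methyl (carbinol hydrogen eclipsing the olefin) sets the new oxirane centre S, which is the threo epoxy alcohol that maps onto the trans-2,3-diol.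

**Step 4**
Reactants: 5 methyl (2E,5R)-5-[(2S)-3,3-dimethyloxiran-2-yl]-5-hydroxy-3-methylpent-2-enoate
Product: 6 methyl (2E,5R)-5-[(2S)-3,3-dimethyloxiran-2-yl]-3-methyl-5-(triethylsilyloxy)pent-2-enoate
Conditions: TESCl, imidazole, CH2Cl2, 0 °C
Reagents that add atoms: chlorotriethylsilane, CC[Si](Cl)(CC)CC
Why: Standard silylation of the secondary alcohol masks the future O3 with the group that is later removed selectively, and no stereocentre is affected.

**Step 5**
Reactants: 6 methyl (2E,5R)-5-[(2S)-3,3-dimethyloxiran-2-yl]-3-methyl-5-(triethylsilyloxy)pent-2-enoate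
Product: 7 (2E,5R)-5-[(2S)-3,3-dimethyloxiran-2-yl]-3-methyl-5-(triethylsilyloxy)pent-2-en-1-ol
Conditions: iBu2AlH (2.3 equiv), CH2Cl2, −78 °C; aq. KNaC4H4O6 (Rochelle salt)
Reagents that add atoms: none
Why: iBu2AlH reduces the conjugated ester to the allylic alcohol by 1,2-hydride delivery at −78 °C, where the trisubstituted epoxide and the silyl ether are inert.

**Step 6**
Reactants: 7 (2E,5R)-5-[(2S)-3,3-dimethyloxiran-2-yl]-3-methyl-5-(triethylsilyloxy)pent-2-en-1-ol
Product: 8 (2E,5R)-5-[(2S)-3,3-dimethyloxiran-2-yl]-3-methyl-5-(triethylsilyloxy)pent-2-en-1-yl acetate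
Conditions: Ac2O, pyridine, DMAP (cat.), CH2Cl2, 0 °C → rt
Reagents that add atoms: acetic anhydride, CC(=O)OC(C)=O
Why: Acetylation gives the allylic acetate, the established olefin terminus for titanocene-mediated epoxypolyprene cyclization, and keeps a free hydroxyl away from the radical chain end.

**Step 7**
Reactants: 8 (2E,5R)-5-[(2S)-3,3-dimethyloxiran-2-yl]-3-methyl-5-(triethylsilyloxy)pent-2-en-1-yl acetate
Product: 9 [(1R,3R,4R)-3-hydroxy-2,2-dimethyl-6-methylidene-4-(triethylsilyloxy)cyclohexyl]methyl acetate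
Conditions: Cp2TiCl2 (2.5 equiv), Mn dust (8 equiv), THF, rt, slow addition of 8 to high dilution; aq. NaH2PO4
Reagents that add atoms: none
Why: Cp2TiCl (trivalent titanium, generated from Cp2TiCl2 and Mn) opens the oxirane homolytically at the C1–O bond to give the tertiary C1 radical and a titanium alkoxide on C2; the radical adds to C6 of the (E)-olefin, and the resulting tertiary C5 radical is trapped by a second Cp2TiCl and loses a β-hydrogen from C18 to give the exocyclic olefin. The closest known reaction is the titanocene-mediated radical cyclization of epoxypolyprenes such as 6,7-epoxygeranyl acetate (Nugent–RajanBabu reagent). The six-membered ring closes in the 6-endo-trig mode, because attack at C5 would join two fully substituted carbons and leave a secondary radical. C2 and C3 are not touched: the C2–O bond persists, so the oxirane configuration becomes the 2R carbinol, and the chair transition state carries O2 and O3 equatorial; the only new stereocentre, C6, is set by that chair with CH2OAc equatorial (cis to O2) and is erased in step 10. The step needs homolysis toward the tertiary radical, which the trisubstituted epoxide secures, and ring closure faster than reduction of that radical by a second Cp2TiCl, which its hindered tertiary nature and slow addition at high dilution secure. The position of the new olefin is immaterial, since all isomers converge on the conjugated aldehyde 13.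

**Step 8**
Reactants: 9 [(1R,3R,4R)-3-hydroxy-2,2-dimethyl-6-methylidene-4-(triethylsilyloxy)cyclohexyl]methyl acetate
Product: 10 [(1R,3R,4R)-3-(tert-butyldimethylsilyloxy)-2,2-dimethyl-6-methylidene-4-(triethylsilyloxy)cyclohexyl]methyl acetate
Conditions: TBSOTf, 2,6-lutidine, CH2Cl2, −40 → 0 °C
Reagents that add atoms: tert-butyldimethylsilyl trifluoromethanesulfonate, CC(C)(C)[Si](C)(C)OS(=O)(=O)C(F)(F)F
Why: The silyl triflate with 2,6-lutidine silylates even the neopentylic C2 hydroxyl, leaving O2 and O3 as differentiated TBS and TES ethers.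

**Step 9**
Reactants: 10 [(1R,3R,4R)-3-(tert-butyldimethylsilyloxy)-2,2-dimethyl-6-methylidene-4-(triethylsilyloxy)cyclohexyl]methyl acetate
Product: 11 [(1R,3R,4R)-3-(tert-butyldimethylsilyloxy)-2,2-dimethyl-6-methylidene-4-(triethylsilyloxy)cyclohexyl]methanol
Conditions: K2CO3 (0.3 equiv), MeOH, 0 °C → rt
Reagents that add atoms: none
Why: Carbonate-catalysed transesterification with methanol (Zemplén-type deacetylation) cleaves the primary acetate while both silyl ethers are stable.

**Step 10**
Reactants: 11 [(1R,3R,4R)-3-(tert-butyldimethylsilyloxy)-2,2-dimethyl-6-methylidene-4-(triethylsilyloxy)cyclohexyl]methanol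
Product: 13 (4R,5R)-5-(tert-butyldimethylsilyloxy)-2,6,6-trimethyl-4-(triethylsilyloxy)cyclohex-1-ene-1-carbaldehyde, via exocyclic-olefin aldehyde 12 (not isolated)
Conditions: Dess–Martin periodinane, NaHCO3, CH2Cl2, 0 °C → rt; aq. Na2S2O3 wash; then DBU (0.3 equiv), CH2Cl2, rt
Reagents that add atoms: none
Why: Dess–Martin oxidation gives the β,γ-unsaturated aldehyde, and DBU removes the doubly activated C6 hydrogen so that reprotonation of the dienolate at the exocyclic methylene moves the olefin into conjugation (base-mediated olefin isomerization), forming the tetrasubstituted C5=C6 bond of the β ring and erasing the C6 stereocentre.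

**Step 11**
Reactants: 13 (4R,5R)-5-(tert-butyldimethylsilyloxy)-2,6,6-trimethyl-4-(triethylsilyloxy)cyclohex-1-ene-1-carbaldehyde; 14 ethyl (2E)-4-(diethoxyphosphoryl)-3-methylbut-2-enoate
Product: 15 ethyl (2E,4E)-5-[(4R,5R)-5-(tert-butyldimethylsilyloxy)-2,6,6-trimethyl-4-(triethylsilyloxy)cyclohex-1-en-1-yl]-3-methylpenta-2,4-dienoate
Conditions: 14 (1.5 equiv), LiN(SiMe3)2, THF/DMPU, −78 → 0 °C; then 13, 0 °C → rt
Reagents that add atoms: none
Why: Horner–Wadsworth–Emmons olefination of the hindered enal with the lithiated C5 phosphonate builds the 7E olefin under thermodynamic control while the 9E geometry comes from the reagent, any 9Z isomer being removed by chromatography.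

**Step 12**
Reactants: 15 ethyl (2E,4E)-5-[(4R,5R)-5-(tert-butyldimethylsilyloxy)-2,6,6-trimethyl-4-(triethylsilyloxy)cyclohex-1-en-1-yl]-3-methylpenta-2,4-dienoate
Product: 16 (2E,4E)-5-[(4R,5R)-5-(tert-butyldimethylsilyloxy)-2,6,6-trimethyl-4-(triethylsilyloxy)cyclohex-1-en-1-yl]-3-methylpenta-2,4-dien-1-ol
Conditions: iBu2AlH (2.5 equiv), CH2Cl2, −78 °C; aq. KNaC4H4O6 (Rochelle salt)
Reagents that add atoms: none
Why: iBu2AlH reduces the dienoate to the primary allylic alcohol by 1,2-reduction without touching the silyl ethers or the olefins.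

**Step 13**
Reactants: 16 (2E,4E)-5-[(4R,5R)-5-(tert-butyldimethylsilyloxy)-2,6,6-trimethyl-4-(triethylsilyloxy)cyclohex-1-en-1-yl]-3-methylpenta-2,4-dien-1-ol
Product: 18 {(2E,4E)-5-[(4R,5R)-5-(tert-butyldimethylsilyloxy)-2,6,6-trimethyl-4-(triethylsilyloxy)cyclohex-1-en-1-yl]-3-methylpenta-2,4-dien-1-yl}triphenylphosphonium bromide, via dienyl bromide 17 (not isolated)
Conditions: CBr4 (1.2 equiv), PPh3 (1.25 equiv), CH2Cl2, 0 °C, dark; then PPh3 (1.5 equiv), rt
Reagents that add atoms: triphenylphosphine, c1ccccc1P(c1ccccc1)c1ccccc1; carbon tetrabromide, BrC(Br)(Br)Br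
Why: Appel bromination under neutral conditions (safe for the TES ether) gives the primary dienyl bromide, which is captured in the same flask by PPh3 in an SN2 quaternization to the C15 phosphonium salt.

**Step 14**
Reactants: 18 {(2E,4E)-5-[(4R,5R)-5-(tert-butyldimethylsilyloxy)-2,6,6-trimethyl-4-(triethylsilyloxy)cyclohex-1-en-1-yl]-3-methylpenta-2,4-dien-1-yl}triphenylphosphonium bromide; 19 (2E,4E,6E)-2,7-dimethylocta-2,4,6-trienedial
Product: 21 (2E,4E,6E,8E,10E,12E)-13-[(4R,5R)-5-(tert-butyldimethylsilyloxy)-2,6,6-trimethyl-4-(triethylsilyloxy)cyclohex-1-en-1-yl]-2,7,11-trimethyltrideca-2,4,6,8,10,12-hexaenal, via phosphorus ylide 20 (not isolated)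
Conditions: 18, NaN(SiMe3)2 (1.0 equiv), THF, −78 °C; added to 19 (3 equiv), THF/CH2Cl2, −78 → 0 °C; then I2 (1 mol%), CH2Cl2, rt, daylight
Reagents that add atoms: none
Why: Wittig olefination of the semi-stabilized ylide with an excess of the symmetrical dialdehyde stops at mono-olefination, and iodine-catalysed equilibration converts the hindered 11Z isomer into the all-E C25 aldehyde that carries the fully silylated ring A.

**Step 15**
Reactants: 18 {(2E,4E)-5-[(4R,5R)-5-(tert-butyldimethylsilyloxy)-2,6,6-trimethyl-4-(triethylsilyloxy)cyclohex-1-en-1-yl]-3-methylpenta-2,4-dien-1-yl}triphenylphosphonium bromide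
Product: 22 {(2E,4E)-5-[(4R,5R)-5-(tert-butyldimethylsilyloxy)-4-hydroxy-2,6,6-trimethylcyclohex-1-en-1-yl]-3-methylpenta-2,4-dien-1-yl}triphenylphosphonium bromide
Conditions: pyridinium p-toluenesulfonate (0.1 equiv), MeOH/CH2Cl2, 0 °C → rt
Reagents that add atoms: none
Why: Acid-catalysed methanolysis (selective desilylation) removes the more labile, less hindered triethylsilyl ether at O3 from a second portion of the salt, while the neopentylic TBS ether at O2 and the phosphonium salt, which is stable to mild acid in methanol, persist; this gives the ring B unit with the single hydroxyl that is to be sulfated.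

**Step 16**
Reactants: 21 (2E,4E,6E,8E,10E,12E)-13-[(4R,5R)-5-(tert-butyldimethylsilyloxy)-2,6,6-trimethyl-4-(triethylsilyloxy)cyclohex-1-en-1-yl]-2,7,11-trimethyltrideca-2,4,6,8,10,12-hexaenal; 22 {(2E,4E)-5-[(4R,5R)-5-(tert-butyldimethylsilyloxy)-4-hydroxy-2,6,6-trimethylcyclohex-1-en-1-yl]-3-methylpenta-2,4-dien-1-yl}triphenylphosphonium bromide
Product: 24 (2R,3R,2'R,3'R)-2,2'-bis(tert-butyldimethylsilyloxy)-3-(triethylsilyloxy)-β,β-caroten-3'-ol, via hydroxy phosphorus ylide 23 (not isolated)
Conditions: 22 (1.3 equiv), NaN(SiMe3)2 (1.25 equiv), THF, −78 °C; 21, −78 °C → rt; then heptane, 80 °C, dark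
Reagents that add atoms: none
Why: A second Wittig olefination joins the ring B unit to the C25 aldehyde, one equivalent of base removing only the far more acidic phosphonium α-hydrogen so that no alkoxide forms beside the O2' silyl ether and silyl migration is avoided, and thermal isomerization converts the new C11'=C12' olefin to E, giving the C40 skeleton with one free hydroxyl.

**Step 17**
Reactants: 24 (2R,3R,2'R,3'R)-2,2'-bis(tert-butyldimethylsilyloxy)-3-(triethylsilyloxy)-β,β-caroten-3'-ol
Product: 25 (2R,3R,2'R,3'R)-2,2'-bis(tert-butyldimethylsilyloxy)-3-(triethylsilyloxy)-β,β-caroten-3'-yl hydrogen sulfate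
Conditions: SO3·pyridine (3 equiv), pyridine, 0 °C → rt, dark
Reagents that add atoms: sulfur trioxide–pyridine complex, [O-]S(=O)(=O)[n+]1ccccc1
Why: O-Sulfonation with SO3·pyridine occurs at the only free hydroxyl, O3' of ring B, under basic non-oxidizing conditions that the polyene and the silyl ethers tolerate.

**Step 18**
Reactants: 25 (2R,3R,2'R,3'R)-2,2'-bis(tert-butyldimethylsilyloxy)-3-(triethylsilyloxy)-β,β-caroten-3'-yl hydrogen sulfate
Product: 26 (2R,3R,2'R,3'R)-2,3,2'-trihydroxy-β,β-caroten-3'-yl hydrogen sulfate (CNP0229621.3)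
Conditions: HF·pyridine (excess), pyridine, THF, 0 °C → rt; aq. NaHCO3; Dowex 50W (H+ form), MeOH, 0 °C
Reagents that add atoms: none
Why: Fluoride-driven cleavage of the three silyl ethers (global desilylation) with buffered HF·pyridine liberates O2, O3 and O2' while the secondary sulfate monoester is expected to survive, and cold acidic resin gives the hydrogen sulfate.

**Compound list**
1 | methyl 3-methylbut-2-enoate | CC(C)=CC(=O)OC | starting material
2 | tert-butyl[(1-methoxy-3-methylbuta-1,3-dien-1-yl)oxy]dimethylsilane (ketene acetal geometry undefined and immaterial) | COC(=CC(C)=C)O[Si](C)(C)C(C)(C)C | intermediate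
3 | 3-methylbut-2-enal | CC(C)=CC=O | starting material
4 | methyl (2E,5R)-5-hydroxy-3,7-dimethylocta-2,6-dienoate | CC(C)=C[C@H](O)C/C(C)=C/C(=O)OC | intermediate
5 | methyl (2E,5R)-5-[(2S)-3,3-dimethyloxiran-2-yl]-5-hydroxy-3-methylpent-2-enoate | CC1(C)O[C@H]1[C@H](O)C/C(C)=C/C(=O)OC | intermediate
6 | methyl (2E,5R)-5-[(2S)-3,3-dimethyloxiran-2-yl]-3-methyl-5-(triethylsilyloxy)pent-2-enoate | CC1(C)O[C@H]1[C@H](O[Si](CC)(CC)CC)C/C(C)=C/C(=O)OC | intermediate
7 | (2E,5R)-5-[(2S)-3,3-dimethyloxiran-2-yl]-3-methyl-5-(triethylsilyloxy)pent-2-en-1-ol | CC1(C)O[C@H]1[C@H](O[Si](CC)(CC)CC)C/C(C)=C/CO | intermediate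
8 | (2E,5R)-5-[(2S)-3,3-dimethyloxiran-2-yl]-3-methyl-5-(triethylsilyloxy)pent-2-en-1-yl acetate | CC1(C)O[C@H]1[C@H](O[Si](CC)(CC)CC)C/C(C)=C/COC(C)=O | intermediate
9 | [(1R,3R,4R)-3-hydroxy-2,2-dimethyl-6-methylidene-4-(triethylsilyloxy)cyclohexyl]methyl acetate | C=C1[C@@H](COC(C)=O)C(C)(C)[C@@H](O)[C@H](O[Si](CC)(CC)CC)C1 | intermediate
10 | [(1R,3R,4R)-3-(tert-butyldimethylsilyloxy)-2,2-dimethyl-6-methylidene-4-(triethylsilyloxy)cyclohexyl]methyl acetate | C=C1[C@@H](COC(C)=O)C(C)(C)[C@@H](O[Si](C)(C)C(C)(C)C)[C@H](O[Si](CC)(CC)CC)C1 | intermediate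
11 | [(1R,3R,4R)-3-(tert-butyldimethylsilyloxy)-2,2-dimethyl-6-methylidene-4-(triethylsilyloxy)cyclohexyl]methanol | C=C1[C@@H](CO)C(C)(C)[C@@H](O[Si](C)(C)C(C)(C)C)[C@H](O[Si](CC)(CC)CC)C1 | intermediate
12 | (1R,3R,4R)-3-(tert-butyldimethylsilyloxy)-2,2-dimethyl-6-methylidene-4-(triethylsilyloxy)cyclohexane-1-carbaldehyde | C=C1[C@@H](C=O)C(C)(C)[C@@H](O[Si](C)(C)C(C)(C)C)[C@H](O[Si](CC)(CC)CC)C1 | intermediate
13 | (4R,5R)-5-(tert-butyldimethylsilyloxy)-2,6,6-trimethyl-4-(triethylsilyloxy)cyclohex-1-ene-1-carbaldehyde | CC1=C(C=O)C(C)(C)[C@@H](O[Si](C)(C)C(C)(C)C)[C@H](O[Si](CC)(CC)CC)C1 | intermediate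
14 | ethyl (2E)-4-(diethoxyphosphoryl)-3-methylbut-2-enoate | CCOC(=O)/C=C(\C)CP(=O)(OCC)OCC | starting material
15 | ethyl (2E,4E)-5-[(4R,5R)-5-(tert-butyldimethylsilyloxy)-2,6,6-trimethyl-4-(triethylsilyloxy)cyclohex-1-en-1-yl]-3-methylpenta-2,4-dienoate | CCOC(=O)/C=C(\C)/C=C/C1=C(C)C[C@@H](O[Si](CC)(CC)CC)[C@H](O[Si](C)(C)C(C)(C)C)C1(C)C | intermediate
16 | (2E,4E)-5-[(4R,5R)-5-(tert-butyldimethylsilyloxy)-2,6,6-trimethyl-4-(triethylsilyloxy)cyclohex-1-en-1-yl]-3-methylpenta-2,4-dien-1-ol | OC/C=C(\C)/C=C/C1=C(C)C[C@@H](O[Si](CC)(CC)CC)[C@H](O[Si](C)(C)C(C)(C)C)C1(C)C | intermediate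
17 | tert-butyl{[(1R,6R)-3-[(1E,3E)-5-bromo-3-methylpenta-1,3-dien-1-yl]-2,2,4-trimethyl-6-(triethylsilyloxy)cyclohex-3-en-1-yl]oxy}dimethylsilane | BrC/C=C(\C)/C=C/C1=C(C)C[C@@H](O[Si](CC)(CC)CC)[C@H](O[Si](C)(C)C(C)(C)C)C1(C)C | intermediate
18 | {(2E,4E)-5-[(4R,5R)-5-(tert-butyldimethylsilyloxy)-2,6,6-trimethyl-4-(triethylsilyloxy)cyclohex-1-en-1-yl]-3-methylpenta-2,4-dien-1-yl}triphenylphosphonium bromide | [Br-].c1ccccc1[P+](c1ccccc1)(c1ccccc1)C/C=C(\C)/C=C/C1=C(C)C[C@@H](O[Si](CC)(CC)CC)[C@H](O[Si](C)(C)C(C)(C)C)C1(C)C | intermediate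
19 | (2E,4E,6E)-2,7-dimethylocta-2,4,6-trienedial | O=C/C(C)=C/C=C/C=C(\C)C=O | starting material
20 | {(2E,4E)-5-[(4R,5R)-5-(tert-butyldimethylsilyloxy)-2,6,6-trimethyl-4-(triethylsilyloxy)cyclohex-1-en-1-yl]-3-methylpenta-2,4-dien-1-ylidene}triphenylphosphorane | c1ccccc1P(c1ccccc1)(c1ccccc1)=C/C=C(\C)/C=C/C1=C(C)C[C@@H](O[Si](CC)(CC)CC)[C@H](O[Si](C)(C)C(C)(C)C)C1(C)C | intermediate
21 | (2E,4E,6E,8E,10E,12E)-13-[(4R,5R)-5-(tert-butyldimethylsilyloxy)-2,6,6-trimethyl-4-(triethylsilyloxy)cyclohex-1-en-1-yl]-2,7,11-trimethyltrideca-2,4,6,8,10,12-hexaenal | O=C/C(C)=C/C=C/C=C(C)/C=C/C=C(C)/C=C/C1=C(C)C[C@@H](O[Si](CC)(CC)CC)[C@H](O[Si](C)(C)C(C)(C)C)C1(C)C | intermediate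
22 | {(2E,4E)-5-[(4R,5R)-5-(tert-butyldimethylsilyloxy)-4-hydroxy-2,6,6-trimethylcyclohex-1-en-1-yl]-3-methylpenta-2,4-dien-1-yl}triphenylphosphonium bromide | [Br-].c1ccccc1[P+](c1ccccc1)(c1ccccc1)C/C=C(\C)/C=C/C1=C(C)C[C@@H](O)[C@H](O[Si](C)(C)C(C)(C)C)C1(C)C | intermediate
23 | {(2E,4E)-5-[(4R,5R)-5-(tert-butyldimethylsilyloxy)-4-hydroxy-2,6,6-trimethylcyclohex-1-en-1-yl]-3-methylpenta-2,4-dien-1-ylidene}triphenylphosphorane | c1ccccc1P(c1ccccc1)(c1ccccc1)=C/C=C(\C)/C=C/C1=C(C)C[C@@H](O)[C@H](O[Si](C)(C)C(C)(C)C)C1(C)C | intermediate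
24 | (2R,3R,2'R,3'R)-2,2'-bis(tert-butyldimethylsilyloxy)-3-(triethylsilyloxy)-β,β-caroten-3'-ol | CC1=C(/C=C/C(C)=C/C=C/C(C)=C/C=C/C=C(C)/C=C/C=C(C)/C=C/C2=C(C)C[C@@H](O)[C@H](O[Si](C)(C)C(C)(C)C)C2(C)C)C(C)(C)[C@@H](O[Si](C)(C)C(C)(C)C)[C@H](O[Si](CC)(CC)CC)C1 | intermediate
25 | (2R,3R,2'R,3'R)-2,2'-bis(tert-butyldimethylsilyloxy)-3-(triethylsilyloxy)-β,β-caroten-3'-yl hydrogen sulfate | CC1=C(/C=C/C(C)=C/C=C/C(C)=C/C=C/C=C(C)/C=C/C=C(C)/C=C/C2=C(C)C[C@@H](OS(=O)(=O)O)[C@H](O[Si](C)(C)C(C)(C)C)C2(C)C)C(C)(C)[C@@H](O[Si](C)(C)C(C)(C)C)[C@H](O[Si](CC)(CC)CC)C1 | intermediate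
26 | (2R,3R,2'R,3'R)-2,3,2'-trihydroxy-β,β-caroten-3'-yl hydrogen sulfate (CNP0229621.3) | CC1=C(/C=C/C(C)=C/C=C/C(C)=C/C=C/C=C(C)/C=C/C=C(C)/C=C/C2=C(C)C[C@@H](OS(=O)(=O)O)[C@H](O)C2(C)C)C(C)(C)[C@@H](O)[C@H](O)C1 | target

**Step count and risk**
Total step count: 18. Longest linear sequence: 17 steps (steps 1–13, then 14, 16, 17 and 18; phosphonium salt 18 is divided between steps 14 and 15, and the two branches meet in step 16).

Steps most likely to fail:

1. Step 7. The tertiary C1 radical may be reduced by a second Cp2TiCl before it cyclizes, leading to deoxygenation or to β-hydride loss to an isopropenyl carbinol instead of ring closure. The fallback sets out from 8 and returns at 9. MeAlCl2 in CH2Cl2 at −78 °C would trigger the polar counterpart, a Lewis-acid-initiated cation–olefin cyclization in which the C5=C6 olefin attacks the tertiary epoxide carbon C1 as the C1–O bond ionizes. The same C1–C6 bond and the same C2 and C3 configurations result, but the C5 cation loses a proton in two directions. This gives 9 together with its endocyclic olefin isomer [(1R,4R,5R)-5-hydroxy-2,6,6-trimethyl-4-(triethylsilyloxy)cyclohex-2-en-1-yl]methyl acetate F1, from which 9 is separated on AgNO3-impregnated silica.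

2. Step 18. Cleavage of the two neopentylic O2 silyl ethers may be too slow, and prolonged exposure may degrade the polyene or solvolyse the sulfate. The fallback sets out from 24 and returns at 26. All three silyl ethers are removed before any sulfate is present (Bu4NF, THF, 40 °C), giving (2R,3R,2'R,3'R)-β,β-carotene-2,3,2',3'-tetrol F2. F2 is then sulfated with a deficit of SO3·pyridine (0.8 equiv, pyridine, 0 °C). The neopentylic 2-hydroxyls should react far more slowly than the 3-hydroxyls, and because F2 is C2-symmetric either 3-hydroxyl gives the same monosulfate, which is 26. Unreacted F2 is recycled and over-sulfated material is removed on reversed phase.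

3. Step 2. Face discrimination on the β,β-disubstituted enal may be poor, or α-attack of the dienolate may compete. The fallback sets out from 2 and 3 and returns at 4. BF3·OEt2 (CH2Cl2, −78 °C) promotes the achiral vinylogous Mukaiyama aldol to the racemate, that is 4 together with its enantiomer methyl (2E,5S)-5-hydroxy-3,7-dimethylocta-2,6-dienoate F3. Dess–Martin oxidation of the mixture gives the enone methyl (2E)-3,7-dimethyl-5-oxoocta-2,6-dienoate F4. Corey–Bakshi–Shibata reduction ((S)-2-methyl-CBS-oxazaborolidine 10 mol%, catecholborane, toluene, −78 °C), with the isobutenyl group acting as the large substituent, returns enantioenriched 4.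

**Further compounds**
F1 | step 7 | [(1R,4R,5R)-5-hydroxy-2,6,6-trimethyl-4-(triethylsilyloxy)cyclohex-2-en-1-yl]methyl acetate | CC1=C[C@@H](O[Si](CC)(CC)CC)[C@H](O)C(C)(C)[C@@H]1COC(C)=O
F2 | step 18 | (2R,3R,2'R,3'R)-β,β-carotene-2,3,2',3'-tetrol | CC1=C(/C=C/C(C)=C/C=C/C(C)=C/C=C/C=C(C)/C=C/C=C(C)/C=C/C2=C(C)C[C@@H](O)[C@H](O)C2(C)C)C(C)(C)[C@@H](O)[C@H](O)C1
F3 | step 2 | methyl (2E,5S)-5-hydroxy-3,7-dimethylocta-2,6-dienoate | CC(C)=C[C@@H](O)C/C(C)=C/C(=O)OC
F4 | step 2 | methyl (2E)-3,7-dimethyl-5-oxoocta-2,6-dienoate | CC(C)=CC(=O)C/C(C)=C/C(=O)OC
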